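**Plan**
- Retrosynthesis, in order: cut the 7''-O–CH3 bond, which uncovers a C2-symmetric, all-R, doubly 2,3-cis 3,3''-biflavanone with homotopic 7-OH groups. Then cut C2–C3, then C2''–C3'', and last C3–C3''.
- Enabling feature: in each half C2 carries only H, O1 of ring A and the p-anisyl ring B. C2 plus ring B is therefore a 4-methoxybenzyl ether of the ring A phenol in disguise. C3 is the alpha-carbon of the C4 aryl ketone and can be a diazo (carbene) carbon. Counted from C3, O1 is atom 5 and C2 is atom 6, so a carbene at C3 can only insert 1,6 into the doubly activated C2–H and close ring C.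
- Forward, chain: phloroacetophenone is silylated (helpers for 5-OH and 7-OH) and etherified with 4-methoxybenzyl alcohol. Its enolate is then dimerized at the future C3/C3'', the site of the presumed biosynthetic coupling. The resulting symmetrical 1,4-diketone holds every skeletal carbon except the last OCH3.
- Forward, rings: diazo transfer and insertion close ring C of unit 2. A second diazo transfer and insertion close ring C of unit 1. Desilylation and one O-methylation finish the synthesis.
- Stereochemistry: both insertions use the same chiral dirhodium carboxylate, which picks the benzylic H (C2'', then C2) and gives the kinetic cis C2/C3 relation. Twofold catalyst control gives the homochiral R,R,R,R array and diverts mismatched material into a separable meso-type isomer. All later steps are base-free.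

Key step: step 7

Assumption: Rh2(S-PTTL)4 (dirhodium tetrakis[N-phthaloyl-(S)-tert-leucinate], divalent rhodium) is taken to lead to the (2R,3R) series on this substrate class. If it leads to the antipode, Rh2(R-PTTL)4 replaces it in steps 5 and 7 and nothing else changes.

Labels: unit 1 (O1, C2, C3, C4) is the half that ends as the 5,7-dihydroxyflavanone. Unit 2 (double-primed atoms) is the half that ends as the 5-hydroxy-7-methoxyflavanone. In C2-symmetric 11 and 12 the halves are homotopic, and the half closed in step 7 is called unit 1. TIPS = triisopropylsilyl, PMB = 4-methoxybenzyl, Ar* = 2-(PMB-oxy)-4,6-bis(TIPS-oxy)phenyl.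

Step 1
Reactants: 1 2',4',6'-trihydroxyacetophenone (phloroacetophenone)
Product: 2 1-[2-hydroxy-4,6-bis(triisopropylsilyloxy)phenyl]ethanone
Conditions: i-Pr3SiCl (2.1 equiv), imidazole, DMF, 0 °C to rt
Reagents that add atoms: chlorotriisopropylsilane, CC(C)[Si](Cl)(C(C)C)C(C)C
Why: Silyl ether protection of phenols, in which the 4-OH and one of the two equivalent ortho OH groups react while the last OH is held in the hydrogen bond to the acetyl C=O so that silylation should stop at the bis-ether; silyl groups are chosen because they offer the later carbene no activated C–H within reach.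

Step 2
Reactants: 2 1-[2-hydroxy-4,6-bis(triisopropylsilyloxy)phenyl]ethanone; 3 4-methoxybenzyl alcohol
Product: 4 1-[2-(4-methoxybenzyloxy)-4,6-bis(triisopropylsilyloxy)phenyl]ethanone (Ar*–COCH3)
Conditions: PPh3, DIAD, THF, 0 °C to rt
Reagents that add atoms: none
Why: Mitsunobu etherification of the remaining chelated phenol under neutral conditions that spare the aryl silyl ethers, which installs the future C2 and ring B as a PMB ether on the future O1.

Step 3
Reactants: 4 Ar*–COCH3 (two molecules)
Product: 5 1,4-bis(Ar*)butane-1,4-dione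
Conditions: LiN(i-Pr)2, THF, −78 °C; then CuCl2, DMF, −78 °C to rt
Reagents that add atoms: none
Why: Oxidative dimerization of a methyl ketone lithium enolate by CuCl2 (one-electron oxidation to the alpha-keto radical and C–C coupling), a standard entry to symmetrical 1,4-diketones, forms the C3–C3'' bond without creating a stereocenter.

Step 4
Reactants: 5 1,4-bis(Ar*)butane-1,4-dione
Product: 7 2-diazo-1,4-bis(Ar*)butane-1,4-dione, via trifluoroacetyl diketone 6 (not isolated)
Conditions: LiN(SiMe3)2 (1.0 equiv), THF, −78 °C; CF3CO2CH2CF3; 5% aq HCl work-up; then MeSO2N3, Et3N, H2O (1 equiv), MeCN, rt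
Reagents that add atoms: methanesulfonyl azide, CS(=O)(=O)N=[N+]=[N-]; 2,2,2-trifluoroethyl trifluoroacetate, O=C(OCC(F)(F)F)C(F)(F)F (its CF3CO group stays in 6 only)
Why: Detrifluoroacetylative (Regitz-type deacylative) diazo transfer, in which one equivalent of base should give the mono-enolate because a second, vicinal enolization would build a dianion, Claisen trifluoroacetylation activates that one CH2, and the sulfonyl azide then delivers N2 with loss of the trifluoroacetyl group.

Step 5
Reactants: 7 2-diazo-1,4-bis(Ar*)butane-1,4-dione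
Product: 8 (2R,3R)-2-(4-methoxyphenyl)-3-[2-oxo-2-(Ar*)ethyl]-5,7-bis(TIPS-oxy)chroman-4-one (2,3-cis)
Conditions: Rh2(S-PTTL)4 (1 mol %), toluene, −40 to 0 °C, slow addition of 7; neutral work-up
Reagents that add atoms: none
Why: Intramolecular dirhodium-carbene 1,6-C–H insertion, the reaction type known to turn ortho-alkoxyaryl alpha-alkyl diazoketones into 2,3-cis-chroman-4-ones: the carbene at C3'' inserts into the doubly activated (alpha-aryloxy and p-anisyl) CH2 of its own ring A ether, the chiral carboxylate pocket choosing one enantiotopic H with retention (C2'' = R) and the compact transition state placing anisyl and side chain cis (C3'' = R), while bulky ligands and low temperature should hold back 1,2-hydride migration from the acyl-deactivated CH2.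

Step 6
Reactants: 8 (2R,3R)-2-(4-methoxyphenyl)-3-[2-oxo-2-(Ar*)ethyl]-5,7-bis(TIPS-oxy)chroman-4-one
Product: 10 (2R,3R)-3-[1-diazo-2-oxo-2-(Ar*)ethyl]-2-(4-methoxyphenyl)-5,7-bis(TIPS-oxy)chroman-4-one, via trifluoroacetyl ketone 9 (not isolated)
Conditions: LiN(SiMe3)2 (1.05 equiv), THF, −78 °C; CF3CO2CH2CF3; 5% aq HCl work-up; then MeSO2N3, Et3N, H2O (1 equiv), MeCN, 0 °C to rt
Reagents that add atoms: methanesulfonyl azide, CS(=O)(=O)N=[N+]=[N-]; 2,2,2-trifluoroethyl trifluoroacetate, O=C(OCC(F)(F)F)C(F)(F)F (its CF3CO group stays in 9 only)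
Why: The same detrifluoroacetylative diazo transfer, in which the bulky amide base at −78 °C should take a proton of the open side-chain CH2 rather than the hindered tertiary C3''–H and the acidic 1,3-diketone 9 buffers the amine in the second stage, so that the base-labile cis C2''/C3'' pair should survive.

Step 7
Reactants: 10 (2R,3R)-3-[1-diazo-2-oxo-2-(Ar*)ethyl]-2-(4-methoxyphenyl)-5,7-bis(TIPS-oxy)chroman-4-one
Product: 11 (2R,3R,2''R,3''R)-4',4'''-dimethoxy-5,5'',7,7''-tetrakis(TIPS-oxy)-3,3''-biflavanone (cis in both halves, C2-symmetric)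
Conditions: Rh2(S-PTTL)4 (2 mol %), toluene, −40 °C to rt, slow addition of 10; neutral work-up
Reagents that add atoms: none
Why: Rh2(S-PTTL)4 expels N2 from 10 and gives an electrophilic rhodium carbene at C3, which engages the hydridic benzylic C–H of the O1–CH2–anisyl ether in a concerted but asynchronous three-centre transition state, so that C2–C3 forms while H passes from C2 to C3. The closest known reaction type is the dirhodium-carboxylate-catalysed insertion of ortho-alkoxyaryl alpha-alkyl diazoketones that gives 2,3-cis-chroman-4-ones, already used in step 5. Ring C of unit 1 closes by 1,6-insertion to a six-membered ring (in the stepwise limit a 6-(enolendo)-endo-trig attack of the rhodium enolate carbon C3 on the O1=C2 oxocarbenium ion), a five-membered ring being excluded because atom 5 counted from C3 is O1. C2 (R) is set by the choice of the catalyst between the two benzylic hydrogens and by retention at that carbon, C3 (R) by the same transition state, in which the anisyl group on C2 and the C3'' substituent on C3 both point away from the forming ring so that they end cis, and the like relation of C3 to C3'' by the carbene face that the catalyst leaves open, the face it also used in step 5; mismatched material ends as a separable meso-type diastereomer. The step needs insertion to outrun 1,2-migration of the tertiary C3''–H, oxonium ylide formation at O1 followed by Stevens shift of the benzyl group, and attack on the nearby ring B of unit 2: allylic-type strain keeps C3''–H in the plane of the carbene and thus orthogonal to its empty orbital while C4''=O makes that hydrogen less hydridic, the lone pairs of O1 are drawn into the acylated ring A, and the C2–H bond is activated twice over (alpha-oxygen and p-anisyl). Site selectivity is built in, since only one benzylic ether CH2 is left and the 5-O-silyl group offers no activated C–H within reach.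

Step 8
Reactants: 11 (2R,3R,2''R,3''R)-4',4'''-dimethoxy-5,5'',7,7''-tetrakis(TIPS-oxy)-3,3''-biflavanone
Product: 12 (2R,3R,2''R,3''R)-5,5'',7,7''-tetrahydroxy-4',4'''-dimethoxy-3,3''-biflavanone
Conditions: HF·pyridine, pyridine, THF, 0 °C to rt
Reagents that add atoms: none
Why: Fluoride-driven cleavage of the four aryl silyl ethers in a pyridine-buffered, non-basic medium, which avoids the phenoxide and enolate conditions under which C3 epimerizes or ring C opens by retro-oxa-Michael reaction.

Step 9
Reactants: 12 (2R,3R,2''R,3''R)-5,5'',7,7''-tetrahydroxy-4',4'''-dimethoxy-3,3''-biflavanone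
Product: 13 target, (2R,3R,2''R,3''R)-5,5'',7-trihydroxy-7'',4',4'''-trimethoxy-3,3''-biflavanone
Conditions: Me3SiCHN2 (0.8 equiv), MeOH–toluene, 0 °C; recovered 12 is recycled
Reagents that add atoms: trimethylsilyldiazomethane, C[Si](C)(C)C=[N+]=[N-]
Why: Base-free O-methylation of an acidic phenol by diazomethane released from Me3SiCHN2 and methanol, in which only the non-chelated 7-OH groups are acidic enough to react, the two are homotopic in C2-symmetric 12 so that either one gives 13, and a deficit of reagent limits the second methylation, the bis-ether being removed by chromatography.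

**Compound list**
1 | 2',4',6'-trihydroxyacetophenone | CC(=O)c1c(O)cc(O)cc1O | starting material
2 | 1-[2-hydroxy-4,6-bis(triisopropylsilyloxy)phenyl]ethanone | CC(=O)c1c(O)cc(O[Si](C(C)C)(C(C)C)C(C)C)cc1O[Si](C(C)C)(C(C)C)C(C)C | intermediate
3 | 4-methoxybenzyl alcohol | COc1ccc(CO)cc1 | starting material
4 | 1-[2-(4-methoxybenzyloxy)-4,6-bis(triisopropylsilyloxy)phenyl]ethanone | CC(=O)c1c(OCc2ccc(OC)cc2)cc(O[Si](C(C)C)(C(C)C)C(C)C)cc1O[Si](C(C)C)(C(C)C)C(C)C | intermediate
5 | 1,4-bis[2-(4-methoxybenzyloxy)-4,6-bis(triisopropylsilyloxy)phenyl]butane-1,4-dione | COc1ccc(COc2cc(O[Si](C(C)C)(C(C)C)C(C)C)cc(O[Si](C(C)C)(C(C)C)C(C)C)c2C(=O)CCC(=O)c2c(OCc3ccc(OC)cc3)cc(O[Si](C(C)C)(C(C)C)C(C)C)cc2O[Si](C(C)C)(C(C)C)C(C)C)cc1 | intermediate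
6 | 2-trifluoroacetyl derivative of 5 (keto and enol forms) | COc1ccc(COc2cc(O[Si](C(C)C)(C(C)C)C(C)C)cc(O[Si](C(C)C)(C(C)C)C(C)C)c2C(=O)C(C(=O)C(F)(F)F)CC(=O)c2c(OCc3ccc(OC)cc3)cc(O[Si](C(C)C)(C(C)C)C(C)C)cc2O[Si](C(C)C)(C(C)C)C(C)C)cc1 | intermediate
7 | 2-diazo-1,4-bis(Ar*)butane-1,4-dione | COc1ccc(COc2cc(O[Si](C(C)C)(C(C)C)C(C)C)cc(O[Si](C(C)C)(C(C)C)C(C)C)c2C(=O)C(=[N+]=[N-])CC(=O)c2c(OCc3ccc(OC)cc3)cc(O[Si](C(C)C)(C(C)C)C(C)C)cc2O[Si](C(C)C)(C(C)C)C(C)C)cc1 | intermediate
8 | (2R,3R)-2-(4-methoxyphenyl)-3-[2-oxo-2-(Ar*)ethyl]-5,7-bis(TIPS-oxy)chroman-4-one, 2,3-cis | COc1ccc(COc2cc(O[Si](C(C)C)(C(C)C)C(C)C)cc(O[Si](C(C)C)(C(C)C)C(C)C)c2C(=O)C[C@H]2C(=O)c3c(O[Si](C(C)C)(C(C)C)C(C)C)cc(O[Si](C(C)C)(C(C)C)C(C)C)cc3O[C@H]2c2ccc(OC)cc2)cc1 | intermediate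
9 | side-chain trifluoroacetyl derivative of 8 (CH epimers and enol) | COc1ccc(COc2cc(O[Si](C(C)C)(C(C)C)C(C)C)cc(O[Si](C(C)C)(C(C)C)C(C)C)c2C(=O)C(C(=O)C(F)(F)F)[C@H]2C(=O)c3c(O[Si](C(C)C)(C(C)C)C(C)C)cc(O[Si](C(C)C)(C(C)C)C(C)C)cc3O[C@H]2c2ccc(OC)cc2)cc1 | intermediate
10 | (2R,3R)-3-[1-diazo-2-oxo-2-(Ar*)ethyl]-2-(4-methoxyphenyl)-5,7-bis(TIPS-oxy)chroman-4-one | COc1ccc(COc2cc(O[Si](C(C)C)(C(C)C)C(C)C)cc(O[Si](C(C)C)(C(C)C)C(C)C)c2C(=O)C(=[N+]=[N-])[C@H]2C(=O)c3c(O[Si](C(C)C)(C(C)C)C(C)C)cc(O[Si](C(C)C)(C(C)C)C(C)C)cc3O[C@H]2c2ccc(OC)cc2)cc1 | intermediate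
11 | (2R,3R,2''R,3''R)-4',4'''-dimethoxy-5,5'',7,7''-tetrakis(TIPS-oxy)-3,3''-biflavanone | COc1ccc([C@@H]2Oc3cc(O[Si](C(C)C)(C(C)C)C(C)C)cc(O[Si](C(C)C)(C(C)C)C(C)C)c3C(=O)[C@@H]2[C@H]2C(=O)c3c(O[Si](C(C)C)(C(C)C)C(C)C)cc(O[Si](C(C)C)(C(C)C)C(C)C)cc3O[C@H]2c2ccc(OC)cc2)cc1 | intermediate
12 | (2R,3R,2''R,3''R)-5,5'',7,7''-tetrahydroxy-4',4'''-dimethoxy-3,3''-biflavanone | COc1ccc([C@@H]2Oc3cc(O)cc(O)c3C(=O)[C@@H]2[C@H]2C(=O)c3c(O)cc(O)cc3O[C@H]2c2ccc(OC)cc2)cc1 | intermediate
13 | (2R,3R,2''R,3''R)-5,5'',7-trihydroxy-7'',4',4'''-trimethoxy-3,3''-biflavanone (CNP0184936.2) | COc1ccc([C@@H]2Oc3cc(O)cc(O)c3C(=O)[C@@H]2[C@H]2C(=O)c3c(O)cc(OC)cc3O[C@H]2c2ccc(OC)cc2)cc1 | target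

Total step count: 9. Longest linear sequence: 9 steps (1 to 13).

**Steps most likely to fail**

Step 7. The risk is 1,2-hydride migration from C3'' to the carbene carbon, which would drain the carbene before it inserts. A second risk is mismatched double stereodifferentiation between catalyst and the existing half.
- The fallback sets out from 8 and comes back at 11. It forms the same C2–C3 bond without any carbene.
- The side-chain ketone of 8 is O-acetylated through its potassium enolate (KN(SiMe3)2, Ac2O, THF, −78 °C) to the (Z)-enol acetate F1.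
- DDQ with 2,6-dichloropyridine and LiClO4 in 1,2-dichloroethane then removes hydride from the PMB ether CH2.
- The oxocarbenium ion is captured by the enol acetate carbon with loss of the acetyl group. This is the oxidative C–H cleavage and cyclization of PMB ethers known for pyran-4-ones.
- The Z enol acetate and the E oxocarbenium ion again favour the cis pair, and C3'' becomes the controlling element for the relation between the halves.

Step 5. The risk is 1,2-hydride migration from the freely rotating CH2 next to the carbene, which would compete with insertion.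
- The fallback sets out from 7 and comes back at 8. It changes the carbene class.
- Soft enolization of the distal ketone (t-BuMe2SiOTf, Et3N, CH2Cl2, 0 °C) gives the (Z)-siloxyvinyl diazoketone F2. F2 has no sp3 C–H next to the diazo carbon and leads to a donor/acceptor vinylcarbene.
- Insertion with the same Rh2(S-PTTL)4 gives the cis-flavanone enol silyl ether F3.
- AcOH–THF–H2O at 0 °C hydrolyses the enol ether, but not the aryl TIPS ethers, to 8.

Step 6. The risk is deprotonation at C3'', followed by epimerization to the trans isomer or retro-oxa-Michael opening of ring C.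
- The fallback sets out from 7 and comes back at 9. It moves the strong-base operation ahead of any stereocenter.
- Compound 7, whose diazo group tolerates amide bases, is treated with LiN(SiMe3)2 and CF3CO2CH2CF3 at −78 °C. This gives the enolized trifluoroacetyl diazo diketone F4.
- Insertion with Rh2(S-PTTL)4 closes ring C of unit 2 and gives 9 directly.
- Only the buffered MeSO2N3/Et3N stage of step 6 then remains to reach 10.

**Further compounds**
F1 | step 7 | (Z)-enol acetate of the side-chain ketone of 8 | COc1ccc(COc2cc(O[Si](C(C)C)(C(C)C)C(C)C)cc(O[Si](C(C)C)(C(C)C)C(C)C)c2/C(OC(C)=O)=C/[C@H]2C(=O)c3c(O[Si](C(C)C)(C(C)C)C(C)C)cc(O[Si](C(C)C)(C(C)C)C(C)C)cc3O[C@H]2c2ccc(OC)cc2)cc1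
F2 | step 5 | (Z)-2-diazo-4-(tert-butyldimethylsilyloxy)-1,4-bis(Ar*)but-3-en-1-one | COc1ccc(COc2cc(O[Si](C(C)C)(C(C)C)C(C)C)cc(O[Si](C(C)C)(C(C)C)C(C)C)c2C(=O)C(=[N+]=[N-])/C=C(\O[Si](C)(C)C(C)(C)C)c2c(OCc3ccc(OC)cc3)cc(O[Si](C(C)C)(C(C)C)C(C)C)cc2O[Si](C(C)C)(C(C)C)C(C)C)cc1
F3 | step 5 | (2R,3R)-3-[(Z)-2-(Ar*)-2-(tert-butyldimethylsilyloxy)vinyl]-2-(4-methoxyphenyl)-5,7-bis(TIPS-oxy)chroman-4-one | COc1ccc(COc2cc(O[Si](C(C)C)(C(C)C)C(C)C)cc(O[Si](C(C)C)(C(C)C)C(C)C)c2/C(O[Si](C)(C)C(C)(C)C)=C/[C@H]2C(=O)c3c(O[Si](C(C)C)(C(C)C)C(C)C)cc(O[Si](C(C)C)(C(C)C)C(C)C)cc3O[C@H]2c2ccc(OC)cc2)cc1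
F4 | step 6 | 2-diazo-3-trifluoroacetyl-1,4-bis(Ar*)butane-1,4-dione (drawn as keto form) | COc1ccc(COc2cc(O[Si](C(C)C)(C(C)C)C(C)C)cc(O[Si](C(C)C)(C(C)C)C(C)C)c2C(=O)C(=[N+]=[N-])C(C(=O)C(F)(F)F)C(=O)c2c(OCc3ccc(OC)cc3)cc(O[Si](C(C)C)(C(C)C)C(C)C)cc2O[Si](C(C)C)(C(C)C)C(C)C)cc1
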